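The C21 chain of Gentiside I is an unbranched polymethylene rod. Everything rests on cutting the CH2–CH2 bond between chain carbons C12 and C13 (counted from the ester oxygen), far from the ester and the benzene ring. One copper-catalysed sp3–sp3 Kochi coupling joins nonylmagnesium bromide to 12-bromododecyl 2,3-dihydroxybenzoate and completes the target without protecting-group steps. The two phenolic OH groups on ring carbons C2 and C3 are converted in the flask into a magnesium catecholate, whose C2 phenoxide, conjugated with the ester C=O, shields the ester from the Grignard reagent. The precursor comes from one Mitsunobu esterification of 2,3-dihydroxybenzoic acid.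

Key step: step 2

Remark: the target has no stereocentre and no stereogenic double bond; it is achiral, so no stereoselective step is needed. Nonylmagnesium bromide is taken as the commercial solution in diethyl ether.

Step 1
Reactants: 1 2,3-dihydroxybenzoic acid; 2 12-bromododecan-1-ol
Product: 3 12-bromododecyl 2,3-dihydroxybenzoate
Conditions: PPh3 (1.1 equiv), DIAD (1.1 equiv), THF, 0 °C → rt
Reagents that add atoms: none
Why: Mitsunobu esterification: the PPh3/DIAD betaine is protonated by the carboxylic acid, which is far more acidic than the two phenols, and the carboxylate then displaces the alkoxyphosphonium group of the primary alcohol in an SN2 step, so the ester should form with both phenols and the primary C–Br bond untouched.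

Step 2
Reactants: 3 12-bromododecyl 2,3-dihydroxybenzoate; 4 nonylmagnesium bromide
Product: 7 heneicosyl 2,3-dihydroxybenzoate (Gentiside I), via magnesium catecholate of bromo ester 5 (not isolated), via magnesium catecholate of coupled ester 6 (not isolated)
Conditions: 4 (2.0 equiv), THF, −40 °C; then Li2CuCl4 (5 mol %), NMP (4 equiv), 4 (1.4 equiv, slow addition), −20 → 0 °C; then 1 M HCl
Reagents that add atoms: none
Why: Two equivalents of 4 first deprotonate the C2 and C3 phenols (acid–base, nonane is lost) to give the magnesium catecholate 5, in which the C2 phenoxide is conjugated with and chelated to the ester carbonyl, so the ester is deactivated towards 1,2-addition. Further 4 reduces Cu(II) to Cu(I) and forms a nonylcuprate, which should attack the primary C–Br carbon of 5 by SN2-type oxidative addition to a dialkyl-Cu(III) species; reductive elimination then forms the CH2–CH2 bond and returns Cu(I). The closest known reaction type is the copper-catalysed Kochi–Tamura coupling of primary alkyl Grignard reagents with primary alkyl bromides in its NMP-modified (Cahiez) form, including its use on ω-bromo acids and alcohols carried as their magnesium salts. No ring is closed and no stereocentre is formed. The step needs chemoselectivity for C–Br over the ester C=O and cross- over homo-coupling; the catecholate shielding, NMP, low temperature, slow addition of 4 and the unhindered primary bromide twelve carbons from the ring should secure it. Acidic work-up protonates the coupled catecholate 6 to the target 7.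

Compound list
1 | 2,3-dihydroxybenzoic acid | OC(=O)c1cccc(O)c1O | starting material
2 | 12-bromododecan-1-ol | OCCCCCCCCCCCCBr | starting material
3 | 12-bromododecyl 2,3-dihydroxybenzoate | BrCCCCCCCCCCCCOC(=O)c1cccc(O)c1O | intermediate
4 | nonylmagnesium bromide | CCCCCCCCC[Mg]Br | starting material
5 | 12-bromododecyl 2,3-bis(bromomagnesiooxy)benzoate (magnesium catecholate of 3) | BrCCCCCCCCCCCCOC(=O)c1cccc(O[Mg]Br)c1O[Mg]Br | intermediate
6 | heneicosyl 2,3-bis(bromomagnesiooxy)benzoate (magnesium catecholate of 7) | CCCCCCCCCCCCCCCCCCCCCOC(=O)c1cccc(O[Mg]Br)c1O[Mg]Br | intermediate
7 | heneicosyl 2,3-dihydroxybenzoate (Gentiside I) | CCCCCCCCCCCCCCCCCCCCCOC(=O)c1cccc(O)c1O | target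

Total step count: 2
Longest linear sequence: 2 steps

Steps most likely to fail (the route has only two steps, so both are listed, the riskier first):

1. Step 2. The Grignard reagent may add to the ester carbonyl in competition with the coupling. The copper cycle may also stall if the magnesium catecholate aggregates or precipitates, or if the catecholate binds copper. The fallback sets out from 2 and comes back to the route at 7; it forms the same CH2–CH2 bond by a boron/palladium path on a protected catechol. Compound 2 would be esterified with commercial 2,3-bis(benzyloxy)benzoic acid (EDC·HCl, DMAP, CH2Cl2, rt) to 12-bromododecyl 2,3-bis(benzyloxy)benzoate F1. 1-Nonene would be hydroborated with 9-BBN (THF, rt) to B-nonyl-9-borabicyclo[3.3.1]nonane F2. F2 would be coupled with F1 in an alkyl–alkyl Suzuki–Miyaura reaction (Pd(OAc)2, PCy3, K3PO4·H2O, THF, rt) to heneicosyl 2,3-bis(benzyloxy)benzoate F3. Hydrogenolysis of both benzyl ethers (H2, Pd/C, EtOAc, rt) should then give 7.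

2. Step 1. Chemoselectivity may be lost through Mitsunobu O-alkylation of the C3 phenol or acyl transfer onto a phenol, giving ether or oligomeric ester by-products. The fallback sets out from 1 and comes back to the route at 3; it reverses the roles so that the carboxylate is the nucleophile. Compound 1 would be alkylated with an excess (about 4 equiv) of commercial 1,12-dibromododecane (KHCO3, DMF, 40 °C). Bicarbonate ionises only the carboxylic acid, so 3 should form directly, and the excess dibromide would be recovered by chromatography. No new compound is made on this path.

Further compounds
F1 | step 2 | 12-bromododecyl 2,3-bis(benzyloxy)benzoate | BrCCCCCCCCCCCCOC(=O)c1cccc(OCc2ccccc2)c1OCc1ccccc1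
F2 | step 2 | B-nonyl-9-borabicyclo[3.3.1]nonane | CCCCCCCCCB1C2CCCC1CCC2
F3 | step 2 | heneicosyl 2,3-bis(benzyloxy)benzoate | CCCCCCCCCCCCCCCCCCCCCOC(=O)c1cccc(OCc2ccccc2)c1OCc1ccccc1
F0 | step 1 | none | none
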